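**Retrosynthetic overview**
1. Numbering used here: ring carbons C1–C10 (C10 = C(Me)–O, C9 = its CH2, C8 = CH–O-acyl, C7/C6 = lactone fusion, C5 = ether CH, C4 = C–CO2Me, C3 = alkene CH), lactone carbons C11–C13; ring A = O/C10/C1–C5, ring B = O/C10/C9–C5. Last events: acylation of C8–OH with the silyl-protected (S)-acid 26 and Mannich methylenation at C11.
2. Ring A, and with it the ten-membered carbocycle, comes from an intramolecular Horner–Wadsworth–Emmons closure of C3=C4 in aldehyde-phosphonate 19; the bridging constraint fixes C5.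
3. Key disconnection, a (3+4) annulation: C8–C9 and O–C5 are cut together, giving the β-oxido organometallic from epoxide 5 and the aldehyde/alkylidene phosphonoacetate 14; their union forms ring B.
4. Enabling feature: C10 carries both the ether oxygen and the C9 methylene, so O–C10–C9 is a 1,3-C,O-dianion stored in a 2,2-disubstituted epoxide; C8 and C5 stand 1,4 across the trans C6–C7 bond of the γ-lactone and can be a formyl carbon and the β-carbon of an alkylidene phosphonoacetate. These seven atoms are ring B.
5. Ring order: γ-lactone (kept from butenolide 6), then ring B (step 9), then ring A and the carbocycle (step 11). C10 and the side-chain carbinol come from (R)-2-methylglycidol 1, C6 from 6, C7 from cuprate addition, C8 from ketone reduction.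

Key step: step 9

Remark: compounds 1, 3, 6 and 11 are assumed to be commercial; the C3=C4 alkene lies in the seven-membered ring A, so its geometry is fixed and carries no descriptor.

Step 1
Reactants: 1 (R)-(2-methyloxiran-2-yl)methanol [(R)-2-methylglycidol]
Product: 2 [(2S)-2-methyloxiran-2-yl]methyl 4-methylbenzenesulfonate
Conditions: TsCl, Et3N, DMAP (cat.), CH2Cl2, 0 °C
Reagents that add atoms: p-toluenesulfonyl chloride, Cc1ccc(cc1)S(Cl)(=O)=O
Why: O-sulfonylation of the primary alcohol without alkoxide formation leaves the quaternary centre untouched (the descriptor changes from R to S only through the priority rules).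

Step 2
Reactants: 2 [(2S)-2-methyloxiran-2-yl]methyl 4-methylbenzenesulfonate; 3 (1,3-dioxolan-2-ylmethyl)magnesium bromide
Product: 5 (2S)-2-[2-(1,3-dioxolan-2-yl)ethyl]-2-methyloxirane, via hydroxy tosylate 4 (not isolated)
Conditions: CuI (10 mol %), THF, −30 → 0 °C; aq. NH4Cl; then K2CO3, MeOH, rt
Reagents that add atoms: none
Why: Copper-catalysed Grignard opening of the epoxide at its CH2 terminus, then base-induced 3-exo-tet closure of the tertiary alkoxide onto the tosylate (the epoxide transposition known for glycidyl sulfonates), should deliver C1–C3 and C9 without breaking a bond to the future C10.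

Step 3
Reactants: 6 (5S)-5-(hydroxymethyl)furan-2(5H)-one
Product: 7 (5S)-5-{[tert-butyl(dimethyl)silyl]oxymethyl}furan-2(5H)-one
Conditions: TBSCl, imidazole, DMF, 0 °C → rt
Reagents that add atoms: tert-butyldimethylsilyl chloride, CC(C)(C)[Si](C)(C)Cl
Why: Standard silylation of the primary alcohol; imidazole does not enolise the butenolide, so C6 is preserved.

Step 4
Reactants: 7 (5S)-5-{[tert-butyl(dimethyl)silyl]oxymethyl}furan-2(5H)-one
Product: 8 (4R,5S)-5-{[tert-butyl(dimethyl)silyl]oxymethyl}-4-vinyldihydrofuran-2(3H)-one (trans)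
Conditions: CH2=CHMgBr, CuBr·SMe2, THF, −78 °C; aq. NH4Cl
Reagents that add atoms: vinylmagnesium bromide, C=C[Mg]Br
Why: Cuprate conjugate addition to a 5-substituted butenolide occurs anti to the C5 substituent, which should set C7 trans to C6.

Step 5
Reactants: 8 (4R,5S)-5-{[tert-butyl(dimethyl)silyl]oxymethyl}-4-vinyldihydrofuran-2(3H)-one
Product: 9 (4R,5S)-5-(hydroxymethyl)-4-vinyldihydrofuran-2(3H)-one
Conditions: HF·pyridine, THF, 0 °C → rt
Reagents that add atoms: none
Why: Fluoride cleavage of the primary silyl ether under non-basic conditions that leave the lactone alone.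

Step 6
Reactants: 9 (4R,5S)-5-(hydroxymethyl)-4-vinyldihydrofuran-2(3H)-one
Product: 10 (2S,3R)-5-oxo-3-vinyltetrahydrofuran-2-carbaldehyde
Conditions: Dess–Martin periodinane, NaHCO3, CH2Cl2, 0 °C → rt
Reagents that add atoms: none
Why: Dess–Martin oxidation should give the α-alkoxy aldehyde without base, so C6 is not epimerised.

Step 7
Reactants: 10 (2S,3R)-5-oxo-3-vinyltetrahydrofuran-2-carbaldehyde; 11 trimethyl phosphonoacetate
Product: 12 methyl 2-(dimethoxyphosphoryl)-3-[(2S,3R)-5-oxo-3-vinyltetrahydrofuran-2-yl]prop-2-enoate (E/Z mixture)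
Conditions: TiCl4, N-methylmorpholine, THF, 0 °C → rt
Reagents that add atoms: none
Why: Knoevenagel condensation (TiCl4/amine variant) of an aliphatic aldehyde with a phosphonoacetate should give the alkylidene phosphonoacetate; any C6 epimerisation through the vinylogous enolate would only return the more stable trans-lactone.

Step 8
Reactants: 12 methyl 2-(dimethoxyphosphoryl)-3-[(2S,3R)-5-oxo-3-vinyltetrahydrofuran-2-yl]prop-2-enoate
Product: 14 methyl 2-(dimethoxyphosphoryl)-3-[(2S,3S)-3-formyl-5-oxotetrahydrofuran-2-yl]prop-2-enoate, via ozonide 13 (not isolated)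
Conditions: O3, CH2Cl2, −78 °C (Sudan Red 7B end point); then Me2S, −78 °C → rt
Reagents that add atoms: ozone, [O-][O+]=O
Why: Ozonolysis should be chemoselective for the electron-rich monosubstituted vinyl group over the doubly acceptor-substituted alkene, and reductive work-up gives the C8 aldehyde, which is used at once.

Step 9
Reactants: 5 (2S)-2-[2-(1,3-dioxolan-2-yl)ethyl]-2-methyloxirane; 14 methyl 2-(dimethoxyphosphoryl)-3-[(2S,3S)-3-formyl-5-oxotetrahydrofuran-2-yl]prop-2-enoate
Product: 18 ring-B oxepane fused trans to the γ-lactone, carrying at C10 the methyl and 2-(1,3-dioxolan-2-yl)ethyl groups, at C8 a hydroxyl and at C5 a CH(CO2Me)P(O)(OMe)2 group (C6, C7, C10 as in 32; epimer mixture at C4, C5, C8), via dilithio alkoxide 15 (not isolated), via organocerium alkoxide 16 (not isolated), via open-chain dialkoxide 17 (not isolated)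
Conditions: 5 (1.5 equiv), LiDBB (Li 4,4′-di-tert-butylbiphenylide), THF, −78 °C; CeCl3, −78 °C; then 14, −78 → −40 °C; AcOH, −40 °C
Reagents that add atoms: none
Why: Proposed new method: reductive lithiation of the 2,2-disubstituted epoxide 5 cleaves the CH2–O bond and gives the β-oxido primary carbanion 15, a 1,3-C,O-dinucleophile; its cerium derivative 16 adds 1,2 to the aldehyde of 14 (C8–C9), and the tertiary alkoxide closes ring B (O, C10, C9, C8, C7, C6, C5) by a 7-exo-trig oxa-Michael addition to the alkylidene phosphonoacetate (O–C5), leaving the phosphonoacetate that step 11 needs. The closest known reactions are the addition of epoxide-derived β-lithioalkoxides to carbonyl compounds and the oxa-Michael/HWE annulations of hydroxy carbonyl compounds with vinylphosphonates; combining them as a (3+4) annulation of a C,O-dianion with a 1,4-dielectrophile is new. C10 comes unchanged from 5, and C6 and C7 from 14; the new centres at C8 and C4 are not controlled and are erased later (steps 12 and 11), and C5 is formed reversibly and is corrected in step 11 by the bridging constraint. The step needs 1,2-addition to the aldehyde in preference to conjugate addition or enolisation, which the low basicity and carbonyl selectivity of the organocerium at −78 °C should secure. It also needs attack at C5 by the tertiary rather than the new secondary alkoxide; the secondary alkoxide could only form a strained trans-fused bicyclo[3.3.0] tetrahydrofuran on the trans-lactone, and the oxa-Michael addition is reversible. The cold acidic quench should limit migration of the lactone acyl group to the C8 alkoxide.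

Step 10
Reactants: 18 ring-B oxepane adduct (dioxolane)
Product: 19 the corresponding C3 aldehyde (C10 bears a 3-oxopropyl group; epimer mixture at C4, C5, C8)
Conditions: TsOH·H2O (cat.), acetone/H2O, 40 °C
Reagents that add atoms: water, O
Why: Acid-catalysed acetal hydrolysis frees the C3 aldehyde; the ether, lactone and phosphonate are stable to dilute acid.

Step 11
Reactants: 19 ring-B aldehyde-phosphonate
Product: 20 lactone-fused 11-oxabicyclo[4.4.1]undecene with C3=C4–CO2Me, saturated lactone CH2 at C11 and C8–OH (both C8 epimers; C5, C6, C7, C10 as in 32)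
Conditions: LiCl, iPr2NEt, MeCN (0.005 M), rt → 40 °C
Reagents that add atoms: none
Why: Intramolecular Horner–Wadsworth–Emmons olefination (LiCl/amine conditions) should close the seven-membered ring A and thereby the ten-membered carbocycle, because the β-alkoxy phosphonate anion equilibrates its C5 epimers by retro-oxa-Michael/oxa-Michael addition and only the epimer that can bridge C10 and C5 on one face cyclises, so C5 is set by C10.

Step 12
Reactants: 20 bicyclic enoate alcohol (C8 epimers)
Product: 21 the C8 ketone
Conditions: Dess–Martin periodinane, NaHCO3, CH2Cl2, 0 °C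
Reagents that add atoms: none
Why: Buffered, base-free Dess–Martin oxidation should converge both C8 epimers to one ketone without β-elimination of the lactone oxygen or epimerisation at C7.

Step 13
Reactants: 21 C8 ketone
Product: 22 the (8R)-alcohol (C8–OH cis to the C7–C11 bond)
Conditions: NaBH4, CeCl3·7H2O, MeOH/THF, −78 °C; AcOH
Reagents that add atoms: none
Why: Luche reduction is chemoselective for the ketone over enoate and lactone, and hydride should attack the convex face of ring B, anti to the C7–C11 bond, giving the 8R alcohol.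

Step 14
Reactants: 1 (R)-(2-methyloxiran-2-yl)methanol
Product: 23 (2S)-2-methyloxirane-2-carboxylic acid
Conditions: RuCl3·xH2O (cat.), NaIO4, CCl4/MeCN/H2O, rt
Reagents that add atoms: water, O (carboxyl oxygen through the aldehyde hydrate; NaIO4 is the terminal oxidant)
Why: RuO4 oxidation of an epoxy alcohol to the epoxy acid proceeds without an alkoxide, so the quaternary centre cannot racemise by Payne rearrangement.

Step 15
Reactants: 23 (2S)-2-methyloxirane-2-carboxylic acid
Product: 24 (2S)-2-hydroxy-2-methylbut-3-enoic acid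
Conditions: n-BuLi (1 equiv), then Me3S+ I−/n-BuLi, THF, −10 °C → rt; aq. HCl
Reagents that add atoms: trimethylsulfonium iodide, C[S+](C)C.[I-]
Why: One-carbon homologation of a terminal epoxide to an allylic alcohol with dimethylsulfonium methylide (attack at CH2, then β-elimination of Me2S) should turn the oxirane CH2 into the vinyl group without touching the quaternary carbinol centre.

Step 16
Reactants: 24 (2S)-2-hydroxy-2-methylbut-3-enoic acid
Product: 26 (2S)-2-methyl-2-[(triethylsilyl)oxy]but-3-enoic acid, via bis-silyl derivative 25 (not isolated)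
Conditions: Et3SiOTf, 2,6-lutidine, CH2Cl2, −78 → 0 °C; then K2CO3, MeOH/H2O, 0 °C; pH 4
Reagents that add atoms: triethylsilyl trifluoromethanesulfonate, CC[Si](CC)(CC)OS(=O)(=O)C(F)(F)F
Why: The silyl triflate silylates the tertiary alcohol, and the silyl ester formed alongside is cleaved by mild methanolysis.

Step 17
Reactants: 22 (8R)-alcohol; 26 (2S)-2-methyl-2-[(triethylsilyl)oxy]but-3-enoic acid
Product: 28 the C8 ester (triethylsilyl ether, saturated lactone), via mixed anhydride 27 (not isolated)
Conditions: 26, 2,4,6-Cl3C6H2COCl, Et3N, toluene, rt; then 22, DMAP, toluene, rt → 50 °C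
Reagents that add atoms: none
Why: Yamaguchi esterification through the mixed anhydride should acylate the hindered secondary C8 alcohol under weakly basic conditions without touching any stereocentre.

Step 18
Reactants: 28 C8 ester with saturated lactone
Product: 31 the α-methylene lactone (triethylsilyl ether), via Mannich base 29 (not isolated), via methiodide 30 (not isolated)
Conditions: LDA, THF, −78 °C; CH2=NMe2+ I−, −78 → 0 °C; MeI, MeOH, rt; aq. NaHCO3
Reagents that add atoms: Eschenmoser's salt (N,N-dimethylmethyleneiminium iodide), C[N+](C)=C.[I-]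
Why: Mannich reaction of the kinetically formed lactone enolate with Eschenmoser's salt, quaternisation and E1cB elimination is the standard α-methylenation of γ-lactones, and the C8 ester has no α-hydrogen.

Step 19
Reactants: 31 α-methylene lactone triethylsilyl ether
Product: 32 CNP0325750.1 (5R,6S,7R,8R,10S; side chain 2S)
Conditions: HF·pyridine, pyridine/THF, 0 °C
Reagents that add atoms: none
Why: HF·pyridine should remove the tertiary triethylsilyl ether without attacking the esters, the α-methylene lactone or the bridging ether.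

**Compound list**
1 | (R)-(2-methyloxiran-2-yl)methanol | C[C@@]1(CO)CO1 | starting material
2 | [(2S)-2-methyloxiran-2-yl]methyl 4-methylbenzenesulfonate | C[C@@]1(COS(=O)(=O)c2ccc(C)cc2)CO1 | intermediate
3 | (1,3-dioxolan-2-ylmethyl)magnesium bromide (THF solution) | Br[Mg]CC1OCCO1 | starting material
4 | (2S)-4-(1,3-dioxolan-2-yl)-2-hydroxy-2-methylbutyl 4-methylbenzenesulfonate | C[C@@](O)(COS(=O)(=O)c1ccc(C)cc1)CCC2OCCO2 | intermediate (not isolated)
5 | (2S)-2-[2-(1,3-dioxolan-2-yl)ethyl]-2-methyloxirane | C[C@]1(CCC2OCCO2)CO1 | intermediate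
6 | (5S)-5-(hydroxymethyl)furan-2(5H)-one | OC[C@H]1OC(=O)C=C1 | starting material
7 | (5S)-5-{[tert-butyl(dimethyl)silyl]oxymethyl}furan-2(5H)-one | CC(C)(C)[Si](C)(C)OC[C@H]1OC(=O)C=C1 | intermediate
8 | (4R,5S)-5-{[tert-butyl(dimethyl)silyl]oxymethyl}-4-vinyldihydrofuran-2(3H)-one | CC(C)(C)[Si](C)(C)OC[C@H]1OC(=O)C[C@@H]1C=C | intermediate
9 | (4R,5S)-5-(hydroxymethyl)-4-vinyldihydrofuran-2(3H)-one | OC[C@H]1OC(=O)C[C@@H]1C=C | intermediate
10 | (2S,3R)-5-oxo-3-vinyltetrahydrofuran-2-carbaldehyde | O=C[C@H]1OC(=O)C[C@@H]1C=C | intermediate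
11 | trimethyl phosphonoacetate | COC(=O)CP(=O)(OC)OC | starting material
12 | methyl 2-(dimethoxyphosphoryl)-3-[(2S,3R)-5-oxo-3-vinyltetrahydrofuran-2-yl]prop-2-enoate (E/Z mixture) | COC(=O)C(=C[C@H]1OC(=O)C[C@@H]1C=C)P(=O)(OC)OC | intermediate
13 | ozonide of 12 (1,2,4-trioxolane at the former vinyl group) | COC(=O)C(=C[C@H]1OC(=O)C[C@@H]1C2OCOO2)P(=O)(OC)OC | intermediate (not isolated)
14 | methyl 2-(dimethoxyphosphoryl)-3-[(2S,3S)-3-formyl-5-oxotetrahydrofuran-2-yl]prop-2-enoate (E/Z mixture) | COC(=O)C(=C[C@H]1OC(=O)C[C@@H]1C=O)P(=O)(OC)OC | intermediate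
15 | dilithio alkoxide from 5 (lithium (2R)-4-(1,3-dioxolan-2-yl)-1-lithio-2-methylbutan-2-olate) | [Li]C[C@@](C)(O[Li])CCC1OCCO1 | intermediate (not isolated)
16 | organocerium alkoxide (CeCl2 on C9, lithium alkoxide on C10) | Cl[Ce](Cl)C[C@@](C)(O[Li])CCC1OCCO1 | intermediate (not isolated)
17 | open-chain dialkoxide after C8–C9 bond formation (cerium alkoxide at C8, lithium alkoxide at C10, alkylidene phosphonoacetate intact) | Cl[Ce](Cl)OC(C[C@@](C)(O[Li])CCC1OCCO1)[C@H]2CC(=O)O[C@@H]2C=C(C(=O)OC)P(=O)(OC)OC | intermediate (not isolated)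
18 | ring-B oxepane adduct: trans-lactone-fused oxepane with C10 methyl and 2-(1,3-dioxolan-2-yl)ethyl, C8–OH, C5–CH(CO2Me)P(O)(OMe)2 (C4, C5, C8 epimer mixture; other centres defined) | OC1C[C@](C)(CCC3OCCO3)OC(C(C(=O)OC)P(=O)(OC)OC)[C@H]2OC(=O)C[C@@H]21 | intermediate
19 | ring-B aldehyde-phosphonate (C10 bears a 3-oxopropyl group; C4, C5, C8 epimer mixture) | OC1C[C@](C)(CCC=O)OC(C(C(=O)OC)P(=O)(OC)OC)[C@H]2OC(=O)C[C@@H]21 | intermediate
20 | lactone-fused 11-oxabicyclo[4.4.1]undecene, C3=C4–CO2Me, C8–OH (C8 epimers), C11 = CH2 | OC1C[C@]2(C)CCC=C(C(=O)OC)[C@@H](O2)[C@H]2OC(=O)C[C@@H]21 | intermediate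
21 | C8 ketone of 20 | O=C1C[C@]2(C)CCC=C(C(=O)OC)[C@@H](O2)[C@H]2OC(=O)C[C@@H]21 | intermediate
22 | (8R)-alcohol (C8–OH cis to C7–C11; all ring centres as in 32) | O[C@@H]1C[C@]2(C)CCC=C(C(=O)OC)[C@@H](O2)[C@H]2OC(=O)C[C@@H]21 | intermediate
23 | (2S)-2-methyloxirane-2-carboxylic acid | C[C@@]1(C(O)=O)CO1 | intermediate
24 | (2S)-2-hydroxy-2-methylbut-3-enoic acid | C=C[C@](C)(O)C(O)=O | intermediate
25 | triethylsilyl (2S)-2-methyl-2-[(triethylsilyl)oxy]but-3-enoate | C=C[C@](C)(O[Si](CC)(CC)CC)C(=O)O[Si](CC)(CC)CC | intermediate (not isolated)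
26 | (2S)-2-methyl-2-[(triethylsilyl)oxy]but-3-enoic acid | C=C[C@](C)(O[Si](CC)(CC)CC)C(O)=O | intermediate
27 | mixed anhydride of 26 with 2,4,6-trichlorobenzoic acid | C=C[C@](C)(O[Si](CC)(CC)CC)C(=O)OC(=O)c1c(Cl)cc(Cl)cc1Cl | intermediate (not isolated)
28 | C8 ester of 22 with 26 (triethylsilyl ether, C11 = CH2) | C=C[C@](C)(O[Si](CC)(CC)CC)C(=O)O[C@@H]1C[C@]2(C)CCC=C(C(=O)OC)[C@@H](O2)[C@H]2OC(=O)C[C@@H]21 | intermediate
29 | C11 dimethylaminomethyl lactone (Mannich base, C11 epimers) | C=C[C@](C)(O[Si](CC)(CC)CC)C(=O)O[C@@H]1C[C@]2(C)CCC=C(C(=O)OC)[C@@H](O2)[C@H]2OC(=O)C(CN(C)C)[C@@H]21 | intermediate (not isolated)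
30 | trimethylammonium iodide of 29 | C=C[C@](C)(O[Si](CC)(CC)CC)C(=O)O[C@@H]1C[C@]2(C)CCC=C(C(=O)OC)[C@@H](O2)[C@H]2OC(=O)C(C[N+](C)(C)C)[C@@H]21.[I-] | intermediate (not isolated)
31 | triethylsilyl ether of the target (α-methylene lactone) | C=C[C@](C)(O[Si](CC)(CC)CC)C(=O)O[C@@H]1C[C@]2(C)CCC=C(C(=O)OC)[C@@H](O2)[C@H]2OC(=O)C(=C)[C@@H]21 | intermediate
32 | CNP0325750.1 | C=C[C@](C)(O)C(=O)O[C@@H]1C[C@]2(C)CCC=C(C(=O)OC)[C@@H](O2)[C@H]2OC(=O)C(=C)[C@@H]21 | target

**Step count and risks**
Total step count: 19. Longest linear sequence: 14 steps (6 → 32 through steps 3–13 and 17–19).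

Steps most likely to fail:

1. Step 9 (proposed method). The organometallic may add conjugately to the alkylidene phosphonoacetate, or deprotonate the β-acyloxy aldehyde and trigger β-elimination, instead of adding 1,2. Ring closure by the tertiary alkoxide may be slow, and the lactone acyl group may migrate to the new C8 alkoxide. Fallback with known chemistry, setting out from 8 and returning at 18: ozonolysis of 8 (O3; Me2S) gives the formyl lactone silyl ether F1. Addition of the organocerium 16 (made from 5 as in step 9) to F1, which has no Michael acceptor, gives the silyl-protected diol F2. HF·pyridine gives the triol F3. Oxidation of the primary alcohol alone (TEMPO, PhI(OAc)2) gives the hydroxy aldehyde F4. Knoevenagel condensation of F4 with 11 (piperidinium acetate) and oxa-Michael closure by the C10 hydroxyl on the alkylidene so formed gives 18.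

2. Step 11. The C5 epimers may fail to equilibrate under the mild base, the aldehyde-phosphonate may oligomerise, or the lactone may migrate to the free C8 hydroxyl. Fallback, setting out from 18 and returning at 20: olefination of the phosphonate with aqueous formaldehyde and K2CO3 gives the acrylate F5, whose 5R epimer is separated and carried on. Acetal hydrolysis (TsOH, wet acetone) gives the aldehyde F6. Wittig methylenation (Ph3P=CH2, THF, −78 °C) gives the diene F7. Ring-closing metathesis with the second-generation Hoveyda–Grubbs catalyst (toluene, 80 °C, high dilution) closes ring A and gives 20.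

3. Step 18. The amide base may deprotonate the γ-position of the enoate or add to it instead of enolising the lactone. Fallback, setting out from 28 and returning at 31: carboxylation of the lactone α-position with methyl magnesium carbonate (MeOMgOCO2Me, DMF, 120 °C) gives the α-carboxy lactone F8. Decarboxylative Mannich methylenation (aq. HCHO, Et2NH, AcOH/NaOAc) then gives 31.

**Further compounds**
F1 | step 9 | (2S,3S)-2-{[tert-butyl(dimethyl)silyl]oxymethyl}-5-oxotetrahydrofuran-3-carbaldehyde | CC(C)(C)[Si](C)(C)OC[C@H]1OC(=O)C[C@@H]1C=O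
F2 | step 9 | silyl-protected diol (C8–OH epimers, C10–OH, dioxolane chain) | CC(C)(C)[Si](C)(C)OC[C@H]1OC(=O)C[C@@H]1C(O)C[C@@](C)(O)CCC2OCCO2
F3 | step 9 | triol (C5–OH, C8–OH, C10–OH) | OC[C@H]1OC(=O)C[C@@H]1C(O)C[C@@](C)(O)CCC2OCCO2
F4 | step 9 | hydroxy aldehyde (C5 aldehyde, C8–OH, C10–OH) | O=C[C@H]1OC(=O)C[C@@H]1C(O)C[C@@](C)(O)CCC2OCCO2
F5 | step 11 | ring-B acrylate (C4=CH2, 5R, dioxolane chain, C8–OH epimers) | OC1C[C@](C)(CCC3OCCO3)O[C@H](C(=C)C(=O)OC)[C@H]2OC(=O)C[C@@H]21
F6 | step 11 | ring-B acrylate aldehyde (C3 aldehyde) | OC1C[C@](C)(CCC=O)O[C@H](C(=C)C(=O)OC)[C@H]2OC(=O)C[C@@H]21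
F7 | step 11 | ring-B diene (but-3-enyl at C10, acrylate at C5) | OC1C[C@](C)(CCC=C)O[C@H](C(=C)C(=O)OC)[C@H]2OC(=O)C[C@@H]21
F8 | step 18 | C11 carboxylic acid of 28 (C11 epimers) | C=C[C@](C)(O[Si](CC)(CC)CC)C(=O)O[C@@H]1C[C@]2(C)CCC=C(C(=O)OC)[C@@H](O2)[C@H]2OC(=O)C(C(O)=O)[C@@H]21
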